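**Retrosynthetic overview**

1. The route rests on one feature: the ester oxygen sits on C4 of ring A between the C3 and C5 methyl groups, and the acyl carbon on C1′ of ring B is flanked by C2′‑CH3 and C6′‑OH, with a free C4′‑OH and a C3′ aldehyde; both partners of a normal acylation are therefore crowded.
2. The ester is cut at the O–C4(aryl) bond, not at the acyl–O bond: the ring B carboxylate is the nucleophile and a ring A aryl(2,4,6‑trimethoxyphenyl)iodonium tosylate is the aryl electrophile.
3. Ring A comes from 2,4,5‑trimethylphenol: ortho‑formylation, O‑methylation, oxidation, esterification, iodination of the last C–H, then oxidation at iodine and capture by 1,3,5‑trimethoxybenzene.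
4. Ring B comes from atraric acid: formylation of its single free ring carbon, then cleavage of the crowded methyl ester through the acylium ion.
5. No ring is formed (both benzene rings are bought) and the target has no stereocentre; the fragments are joined in the last step.

Key step: step 9

Remark on numbering: ring A is numbered from the CO2CH3‑bearing carbon (C1; OCH3 on C2, CH3 on C3, C5 and C6, ester oxygen on C4), ring B from the carboxyl‑bearing carbon (C1′; CH3 on C2′ and C5′, CHO on C3′, OH on C4′ and C6′).

**Route**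

Step 1
Reactants: 1 2,4,5‑trimethylphenol
Product: 3 2‑hydroxy‑3,5,6‑trimethylbenzaldehyde, via hydroxymethylphenol 2 (not isolated)
Conditions: MgCl2, Et3N, (CH2O)n, MeCN, reflux; aq. HCl work‑up
Reagents that add atoms: paraformaldehyde (as formaldehyde), C=O
Why: Casnati–Skattebøl ortho‑formylation: the magnesium phenoxide delivers formaldehyde to the only free ortho carbon (C6 of 1), and the benzylic alkoxide 2 is oxidised by a second formaldehyde through an Oppenauer‑type hydride transfer, so the aldehyde should appear at that carbon alone.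

Step 2
Reactants: 3 2‑hydroxy‑3,5,6‑trimethylbenzaldehyde
Product: 4 2‑methoxy‑3,5,6‑trimethylbenzaldehyde
Conditions: MeI, K2CO3, DMF, 40 °C
Reagents that add atoms: iodomethane, CI
Why: Williamson etherification of the phenoxide; the aldehyde has no α‑hydrogen, and carbonate in DMF should break the O–H···O=C hydrogen bond that lowers the reactivity of this phenol.

Step 3
Reactants: 4 2‑methoxy‑3,5,6‑trimethylbenzaldehyde
Product: 5 2‑methoxy‑3,5,6‑trimethylbenzoic acid
Conditions: NaClO2, NaH2PO4, 2‑methyl‑2‑butene, t‑BuOH/H2O, rt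
Reagents that add atoms: sodium chlorite, [Na+].[O-]Cl=O
Why: Pinnick oxidation of the aryl aldehyde through its chlorous acid adduct; 2‑methyl‑2‑butene traps the hypochlorous acid that could otherwise chlorinate the free C4–H of the ring.

Step 4
Reactants: 5 2‑methoxy‑3,5,6‑trimethylbenzoic acid
Product: 6 methyl 2‑methoxy‑3,5,6‑trimethylbenzoate
Conditions: MeI, K2CO3, DMF, rt
Reagents that add atoms: iodomethane, CI
Why: SN2 O‑methylation of the carboxylate takes place at oxygen, away from the carbonyl carbon shielded by the C2 methoxy and C6 methyl groups, so it should succeed where Fischer esterification of a 2,6‑disubstituted benzoic acid is slow.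

Step 5
Reactants: 6 methyl 2‑methoxy‑3,5,6‑trimethylbenzoate
Product: 7 methyl 4‑iodo‑2‑methoxy‑3,5,6‑trimethylbenzoate
Conditions: NIS, TFA, cat. TfOH, 0 °C to rt
Reagents that add atoms: N‑iodosuccinimide, O=C1CCC(=O)N1I
Why: Electrophilic aromatic iodination by acid‑activated NIS at C4, the only ring C–H, which is activated by the flanking C3 and C5 methyl groups while the ester, twisted out of the ring plane by its two ortho substituents, deactivates only weakly.

Step 6
Reactants: 7 methyl 4‑iodo‑2‑methoxy‑3,5,6‑trimethylbenzoate; 8 1,3,5‑trimethoxybenzene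
Product: 10 [3‑methoxy‑4‑(methoxycarbonyl)‑2,5,6‑trimethylphenyl](2,4,6‑trimethoxyphenyl)iodonium tosylate, via hydroxy(tosyloxy)iodoarene 9 (not isolated)
Conditions: mCPBA, TsOH·H2O, MeCN, 75 °C; then 1,3,5‑trimethoxybenzene, rt to 75 °C; Et2O trituration
Reagents that add atoms: p‑toluenesulfonic acid (used as the monohydrate), Cc1ccc(S(=O)(=O)O)cc1
Why: One‑pot diaryliodonium synthesis: mCPBA and TsOH oxidise the aryl iodide to the Koser‑type trivalent iodine species 9, whose iodine is then attacked by the strongly nucleophilic 1,3,5‑trimethoxybenzene in an electrophilic aromatic substitution, giving the aryl(trimethoxyphenyl)iodonium tosylate.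

Step 7
Reactants: 11 atraric acid (methyl 2,4‑dihydroxy‑3,6‑dimethylbenzoate)
Product: 13 methyl 3‑formyl‑4,6‑dihydroxy‑2,5‑dimethylbenzoate, via chloro(methoxy)methyl arene 12 (not isolated)
Conditions: Cl2CHOMe, TiCl4, CH2Cl2, 0 °C to rt; then ice/aq. HCl
Reagents that add atoms: dichloromethyl methyl ether, COC(Cl)Cl; water, O
Why: Rieche formylation: the titanium‑bound phenol directs the chloro(methoxy)carbenium ion to the single free ring carbon of 11 (ortho to the 4‑OH, para to the 2‑OH), and aqueous work‑up hydrolyses the α‑chloro ether 12 to the aldehyde.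

Step 8
Reactants: 13 methyl 3‑formyl‑4,6‑dihydroxy‑2,5‑dimethylbenzoate
Product: 15 3‑formyl‑4,6‑dihydroxy‑2,5‑dimethylbenzoic acid, via acylium hydrogensulfate 14 (not isolated)
Conditions: conc. H2SO4, 0 °C to rt; then ice water
Reagents that add atoms: water, O
Why: AAC1 ester cleavage: in concentrated sulfuric acid the crowded ester (between C2′‑CH3 and C6′‑OH) ionises to the acylium ion 14, stabilised by the ortho and para hydroxyl groups, and water captures it on quenching; the ring has no C–H to sulfonate and the hydrogen‑bonded aldehyde should survive a short exposure at or below room temperature.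

Step 9
Reactants: 15 3‑formyl‑4,6‑dihydroxy‑2,5‑dimethylbenzoic acid; 10 [3‑methoxy‑4‑(methoxycarbonyl)‑2,5,6‑trimethylphenyl](2,4,6‑trimethoxyphenyl)iodonium tosylate
Product: 18 methyl 4‑[(3‑formyl‑4,6‑dihydroxy‑2,5‑dimethylbenzoyl)oxy]‑2‑methoxy‑3,5,6‑trimethylbenzoate (target), via potassium carboxylate 16 (not isolated), via carboxylato‑iodane 17 (not isolated)
Conditions: KOC(CH3)3 (1.0 equiv), THF/toluene, 0 °C to rt; then 10 (1.2 equiv), toluene, 90 °C
Reagents that add atoms: none
Why: One equivalent of KOC(CH3)3 removes only the carboxyl proton of 15; carboxylate 16 displaces tosylate on trivalent iodine to give the T‑shaped iodane 17, and ligand coupling between the carboxylate oxygen and the ipso carbon C4 of ring A forms the O–C4 bond and releases 2‑iodo‑1,3,5‑trimethoxybenzene (monovalent iodine). The closest known reaction type is the metal‑free O‑arylation of carboxylic acids with diaryliodonium salts that carry a trimethoxyphenyl dummy ligand; no ring closes and no stereocentre is formed. The ring A aryl should transfer rather than the trimethoxyphenyl group, because the latter is far more electron‑rich and resists the negative charge that builds at the ipso carbon, and because the C3 and C5 methyl groups push ring A into the equatorial site from which coupling occurs (ortho effect). The carboxylate should react before the phenols: it is the only deprotonated site, the C4′‑OH is hydrogen‑bonded to the formyl oxygen and the C6′‑OH to the carboxylate, and arylation of either phenol oxygen would have to build a tetra‑ortho‑substituted diaryl ether. Neither aryl group on iodine has an ortho hydrogen, so an aryne path cannot operate, ring B has no free ring carbon for C‑arylation, and the carboxylate reacts through oxygen, away from the crowded C1′ carbonyl carbon that makes acyl activation difficult. The acid is heated only as its potassium salt and at moderate temperature to hold back decarboxylation.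

**Compound list**

1 | 2,4,5‑trimethylphenol | Cc1cc(C)c(O)cc1C | starting material
2 | 2‑(hydroxymethyl)‑3,4,6‑trimethylphenol (formed as its magnesium salt, not isolated) | OCc1c(O)c(C)cc(C)c1C | intermediate
3 | 2‑hydroxy‑3,5,6‑trimethylbenzaldehyde | O=Cc1c(O)c(C)cc(C)c1C | intermediate
4 | 2‑methoxy‑3,5,6‑trimethylbenzaldehyde | COc1c(C)cc(C)c(C)c1C=O | intermediate
5 | 2‑methoxy‑3,5,6‑trimethylbenzoic acid | COc1c(C)cc(C)c(C)c1C(=O)O | intermediate
6 | methyl 2‑methoxy‑3,5,6‑trimethylbenzoate | COC(=O)c1c(C)c(C)cc(C)c1OC | intermediate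
7 | methyl 4‑iodo‑2‑methoxy‑3,5,6‑trimethylbenzoate | COC(=O)c1c(C)c(C)c(I)c(C)c1OC | intermediate
8 | 1,3,5‑trimethoxybenzene | COc1cc(OC)cc(OC)c1 | starting material
9 | methyl 4‑[hydroxy(tosyloxy)‑λ3‑iodanyl]‑2‑methoxy‑3,5,6‑trimethylbenzoate (not isolated) | COC(=O)c1c(C)c(C)c(I(O)OS(=O)(=O)c2ccc(C)cc2)c(C)c1OC | intermediate
10 | [3‑methoxy‑4‑(methoxycarbonyl)‑2,5,6‑trimethylphenyl](2,4,6‑trimethoxyphenyl)iodonium tosylate | COC(=O)c1c(C)c(C)c([I+]c2c(OC)cc(OC)cc2OC)c(C)c1OC.Cc1ccc(S(=O)(=O)[O-])cc1 | intermediate
11 | atraric acid (methyl 2,4‑dihydroxy‑3,6‑dimethylbenzoate) | COC(=O)c1c(C)cc(O)c(C)c1O | starting material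
12 | methyl 3‑[chloro(methoxy)methyl]‑4,6‑dihydroxy‑2,5‑dimethylbenzoate (not isolated) | COC(=O)c1c(C)c(C(Cl)OC)c(O)c(C)c1O | intermediate
13 | methyl 3‑formyl‑4,6‑dihydroxy‑2,5‑dimethylbenzoate | COC(=O)c1c(C)c(C=O)c(O)c(C)c1O | intermediate
14 | 3‑formyl‑4,6‑dihydroxy‑2,5‑dimethylbenzoyl cation hydrogensulfate (acylium ion, not isolated) | O=Cc1c(C)c(C#[O+])c(O)c(C)c1O.OS(=O)(=O)[O-] | intermediate
15 | 3‑formyl‑4,6‑dihydroxy‑2,5‑dimethylbenzoic acid | O=Cc1c(C)c(C(=O)O)c(O)c(C)c1O | intermediate
16 | potassium 3‑formyl‑4,6‑dihydroxy‑2,5‑dimethylbenzoate (not isolated) | O=Cc1c(C)c(C(=O)[O-])c(O)c(C)c1O.[K+] | intermediate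
17 | [3‑methoxy‑4‑(methoxycarbonyl)‑2,5,6‑trimethylphenyl](2,4,6‑trimethoxyphenyl)(3‑formyl‑4,6‑dihydroxy‑2,5‑dimethylbenzoyloxy)‑λ3‑iodane (not isolated) | COC(=O)c1c(C)c(C)c(I(OC(=O)c2c(C)c(C=O)c(O)c(C)c2O)c2c(OC)cc(OC)cc2OC)c(C)c1OC | intermediate
18 | methyl 4‑[(3‑formyl‑4,6‑dihydroxy‑2,5‑dimethylbenzoyl)oxy]‑2‑methoxy‑3,5,6‑trimethylbenzoate | COC(=O)c1c(C)c(C)c(OC(=O)c2c(C)c(C=O)c(O)c(C)c2O)c(C)c1OC | target

**Step count**

Total steps: 9. Longest linear sequence: 7 (steps 1 to 6, then step 9); the ring B branch is steps 7 and 8.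

**Steps most likely to fail**

Step 9. The coupling may go astray in three ways: proton transfer within the salt could let a phenoxide oxygen be arylated, the trimethoxyphenyl group could be transferred in place of ring A, or the β‑resorcylate could lose CO2 on heating before it couples. The fallback returns to acyl transfer and sets out from 7 and 15. Palladium‑catalysed hydroxylation of 7 (Pd2(dba)3 as the zerovalent palladium source, t‑BuXPhos, KOH, dioxane/H2O, 100 °C; the mesitoate‑like ester should resist saponification) would give methyl 4‑hydroxy‑2‑methoxy‑3,5,6‑trimethylbenzoate F1. Acid 15 would then be activated with trifluoroacetic anhydride in toluene at room temperature as 3‑formyl‑4,6‑dihydroxy‑2,5‑dimethylbenzoic trifluoroacetic anhydride F2, a small acylium‑like electrophile that tolerates the free ortho hydroxyl group, and F2 would acylate F1. This comes back to the route at the target 18.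

Step 8. Ipso‑protonation in the strong acid could strip the carboxyl or the formyl group from the electron‑rich ring, or the ester could ionise incompletely. The fallback sets out from 11 and frees the acid under neutral conditions at the end. Saponification of 11 before formylation (KOH, DMSO/H2O, 40 °C, cold acidification) would give 2,4‑dihydroxy‑3,6‑dimethylbenzoic acid F3. Selective alkylation of its carboxylate (BnBr, KHCO3, DMF, rt) would give benzyl 2,4‑dihydroxy‑3,6‑dimethylbenzoate F4. Rieche formylation (Cl2CHOMe, TiCl4, CH2Cl2, −20 to 0 °C), passing through benzyl 3‑[chloro(methoxy)methyl]‑4,6‑dihydroxy‑2,5‑dimethylbenzoate F5 (not isolated), would give benzyl 3‑formyl‑4,6‑dihydroxy‑2,5‑dimethylbenzoate F6. Hydrogenolysis (H2, palladium on carbon (Pd/C), EtOAc, rt) would then return to the route at 15.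

Step 5. The iodination could stall at a carbon that is para to the ester and meta to the methoxy group, the hindered iodide could be protodeiodinated again in the acid, or the acid could ionise the crowded ester. The fallback sets out from 6 and brings in iodine by a Sandmeyer‑type sequence. Nitration with the much stronger electrophile (fuming HNO3, Ac2O, 0 °C) would give methyl 2‑methoxy‑3,5,6‑trimethyl‑4‑nitrobenzoate F7. Reduction (Fe, NH4Cl, EtOH/H2O, 70 °C) would give methyl 4‑amino‑2‑methoxy‑3,5,6‑trimethylbenzoate F8. Diazotisation with iodide present (NaNO2, TsOH, KI, MeCN/H2O, 10 °C to rt) would pass through 3‑methoxy‑4‑(methoxycarbonyl)‑2,5,6‑trimethylbenzenediazonium tosylate F9 (not isolated) and return to the route at 7.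

**Further compounds**

F1 | step 9 | methyl 4‑hydroxy‑2‑methoxy‑3,5,6‑trimethylbenzoate | COC(=O)c1c(C)c(C)c(O)c(C)c1OC
F2 | step 9 | 3‑formyl‑4,6‑dihydroxy‑2,5‑dimethylbenzoic trifluoroacetic anhydride | O=Cc1c(C)c(C(=O)OC(=O)C(F)(F)F)c(O)c(C)c1O
F3 | step 8 | 2,4‑dihydroxy‑3,6‑dimethylbenzoic acid | Cc1cc(O)c(C)c(O)c1C(=O)O
F4 | step 8 | benzyl 2,4‑dihydroxy‑3,6‑dimethylbenzoate | Cc1cc(O)c(C)c(O)c1C(=O)OCc1ccccc1
F5 | step 8 | benzyl 3‑[chloro(methoxy)methyl]‑4,6‑dihydroxy‑2,5‑dimethylbenzoate | COC(Cl)c1c(C)c(C(=O)OCc2ccccc2)c(O)c(C)c1O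
F6 | step 8 | benzyl 3‑formyl‑4,6‑dihydroxy‑2,5‑dimethylbenzoate | O=Cc1c(C)c(C(=O)OCc2ccccc2)c(O)c(C)c1O
F7 | step 5 | methyl 2‑methoxy‑3,5,6‑trimethyl‑4‑nitrobenzoate | COC(=O)c1c(C)c(C)c([N+](=O)[O-])c(C)c1OC
F8 | step 5 | methyl 4‑amino‑2‑methoxy‑3,5,6‑trimethylbenzoate | COC(=O)c1c(C)c(C)c(N)c(C)c1OC
F9 | step 5 | 3‑methoxy‑4‑(methoxycarbonyl)‑2,5,6‑trimethylbenzenediazonium tosylate | COC(=O)c1c(C)c(C)c([N+]#N)c(C)c1OC.Cc1ccc(S(=O)(=O)[O-])cc1
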